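Cuts: the diene is opened at the C=C attached to C3 of the isocoumarin (HWE, with the phosphonate on the C3 methylene and the enal on the oxolane), and the enal is opened at its own C=C (Wittig). C5–Cl is then removed, and ring B (the pyranone) is taken apart at C4a–C4, C8a–C1 and O2–C3 into an aryne, a terminal alkyne and CO2.
Enabling feature: C4a and C8a are adjacent carbons of ring A (the benzene ring) and hold the two ends of ring B, namely C4 and the carbonyl carbon C1. While C5 still bears hydrogen, C8a alone has an oxygenated neighbour (C8), so a C4a≡C8a aryne is biased by a single alkoxy group.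
Forward order: ring A comes from phloroglucinol as an o-silylaryl triflate and ring B closes in the aryne coupling. Chlorine then enters at C5 and the C3 arm becomes a phosphonate. Ring C (the oxolane) is carried over from 2-deoxy-D-ribose, the two halves are joined by HWE olefination, and one acid step frees all three hydroxyl groups.
Stereochemistry: oxolane C2 (R) and C3 (S) are C4 and C3 of 2-deoxy-D-ribose. C5 (S) is set by silane reduction of a methyl-substituted oxocarbenium ion on the face of the C3 oxygen, and both E double bonds come from stabilised phosphorus reagents.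

Key step: step 6

Remark: isocoumarin numbering is C1 (C=O), O2, C3, C4, C4a, C5–C8, C8a; oxolane numbering is O1, C2 (side chain), C3 (oxygen), C4, C5 (methyl); 2-deoxy-D-ribose is drawn open-chain in the list and is assumed to react in step 11 through its lactol forms.

Step 1
Reactants: 1 phloroglucinol (benzene-1,3,5-triol)
Product: 2 3,5-bis(methoxymethoxy)phenol
Conditions: MOMCl (2 equiv), i-Pr2NEt, DMF, 0 °C → rt
Reagents that add atoms: chloromethyl methyl ether (MOMCl), COCCl
Why: Base-mediated O-alkylation (Williamson-type acetal ether formation) of the threefold-symmetric triphenol with two equivalents of MOMCl should give the bis-ether as the main statistical product, and the mono- and tris-ethers can be separated and recycled.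

Step 2
Reactants: 2 3,5-bis(methoxymethoxy)phenol
Product: 3 2-bromo-3,5-bis(methoxymethoxy)phenol
Conditions: NBS (1 equiv), i-Pr2NH (cat.), CH2Cl2, −78 → 0 °C
Reagents that add atoms: N-bromosuccinimide, O=C1CCC(=O)N1Br
Why: Electrophilic aromatic bromination under amine-catalysed, phenol-directed conditions should place bromine ortho to the free OH, since the two equivalent positions C2/C6 receive bromine through hydrogen bonding to the phenol and are less crowded than C4, which lies between two MOM ethers.

Step 3
Reactants: 3 2-bromo-3,5-bis(methoxymethoxy)phenol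
Product: 4 [2-bromo-3,5-bis(methoxymethoxy)phenoxy]trimethylsilane
Conditions: (Me3Si)2NH, THF, 65 °C; evaporation
Reagents that add atoms: hexamethyldisilazane, C[Si](C)(C)N[Si](C)(C)C
Why: O-Silylation of a phenol with hexamethyldisilazane is neutral and gives only ammonia beside the ether, so the moisture-sensitive product can be freed of volatiles and lithiated directly.

Step 4
Reactants: 4 [2-bromo-3,5-bis(methoxymethoxy)phenoxy]trimethylsilane
Product: 7 3,5-bis(methoxymethoxy)-2-(trimethylsilyl)phenyl trifluoromethanesulfonate, via aryllithium 5 (not isolated), via lithium phenoxide 6 (not isolated)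
Conditions: n-BuLi, THF, −78 °C; then Tf2O, −78 → 0 °C
Reagents that add atoms: trifluoromethanesulfonic anhydride, O=S(=O)(OS(=O)(=O)C(F)(F)F)C(F)(F)F
Why: Bromine–lithium exchange is faster than MOM-directed deprotonation at −78 °C, aryllithium 5 undergoes the 1,3 O→C silyl shift (retro-Brook rearrangement) driven by phenoxide formation, and O-triflation of 6 completes the standard route to o-silylaryl triflates.

Step 5
Reactants: 8 propargyl alcohol (prop-2-yn-1-ol)
Product: 9 triisopropyl(prop-2-ynyloxy)silane
Conditions: TIPSCl, imidazole, CH2Cl2, rt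
Reagents that add atoms: chlorotriisopropylsilane, CC(C)[Si](Cl)(C(C)C)C(C)C
Why: Imidazole-promoted silylation of a primary alcohol is routine, and the bulky TIPS group is chosen so that the ether should outlast the fluoride used in step 6.

Step 6
Reactants: 7 3,5-bis(methoxymethoxy)-2-(trimethylsilyl)phenyl trifluoromethanesulfonate; 9 triisopropyl(prop-2-ynyloxy)silane; 10 carbon dioxide
Product: 13 6,8-bis(methoxymethoxy)-3-(triisopropylsilyloxymethyl)isochromen-1-one, via aryne 11 (not isolated), via caesium alkynylbenzoate 12 (not isolated)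
Conditions: (IPr)CuCl (10 mol %; IPr = 1,3-bis(2,6-diisopropylphenyl)imidazol-2-ylidene), CsF, Cs2CO3, CO2 (1 atm), MeCN–THF, 50 °C
Reagents that add atoms: none
Why: Fluoride attacks the silicon of 7 and triflate departs, releasing aryne 11, while Cs2CO3 and (IPr)CuCl turn 9 into the copper acetylide; the acetylide carbon adds to C4a, the aryne terminus remote from the C8 oxygen, so that the new aryl–copper bond sits at C8a, where the adjacent C–O dipole and MOM chelation stabilise it (bond C4a–C4). The NHC-bound arylcopper then inserts CO2 (bond C8a–C1) to give carboxylate 12 (drawn as its caesium salt), the monovalent copper centre π-activates the alkyne, the carboxylate oxygen attacks C3 anti to the metal (bond O2–C3), and protonolysis of the C4–Cu bond by a further molecule of 9 regenerates the acetylide. The closest known reaction type is the NHC–copper-catalysed three-component coupling of o-silylaryl triflates, terminal alkynes and CO2 to 3-substituted isocoumarins, applied here to a dialkoxyaryne and a propargylic silyl ether. Ring B closes in the 6-endo-dig mode and no stereocentre is created. Two selectivities are required: the sense of addition across the aryne, secured because only one aryne carbon (C8a) is flanked by an alkoxy group while chlorine is still absent from C5, and 6-endo over 5-exo closure, secured by soft copper activation of an alkyl-substituted alkyne in place of purely base-mediated lactonisation. Slow aryne release from sparingly soluble CsF under a CO2 atmosphere should keep carboxylation ahead of simple protonation of the arylcopper.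

Step 7
Reactants: 13 6,8-bis(methoxymethoxy)-3-(triisopropylsilyloxymethyl)isochromen-1-one
Product: 14 5-chloro-6,8-bis(methoxymethoxy)-3-(triisopropylsilyloxymethyl)isochromen-1-one
Conditions: NCS (1.05 equiv), DMF, rt, dark
Reagents that add atoms: N-chlorosuccinimide, O=C1CCC(=O)N1Cl
Why: Electrophilic aromatic chlorination should take C5, which is para to the C8 oxygen, ortho to the C6 oxygen and next to only one alkoxy group, rather than C7, which is wedged between both MOM ethers, in line with the halogenation of 5-alkylresorcinol diethers beside the alkyl group, while C4 of the enol ester is less activated and is screened by the TIPS-oxymethyl arm.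

Step 8
Reactants: 14 5-chloro-6,8-bis(methoxymethoxy)-3-(triisopropylsilyloxymethyl)isochromen-1-one
Product: 15 5-chloro-3-(hydroxymethyl)-6,8-bis(methoxymethoxy)isochromen-1-one
Conditions: HF·pyridine, pyridine, THF, 0 °C → rt
Reagents that add atoms: none
Why: Fluoride-mediated desilylation with pyridine-buffered HF cleaves the primary TIPS ether without the basic conditions that could open the lactone, and aryl MOM ethers are inert to this reagent.

Step 9
Reactants: 15 5-chloro-3-(hydroxymethyl)-6,8-bis(methoxymethoxy)isochromen-1-one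
Product: 16 3-(bromomethyl)-5-chloro-6,8-bis(methoxymethoxy)isochromen-1-one
Conditions: CBr4, PPh3, CH2Cl2, 0 °C
Reagents that add atoms: tetrabromomethane, BrC(Br)(Br)Br
Why: The Appel reaction turns the allylic-type primary alcohol into the bromide by SN2 displacement of an oxyphosphonium ion under neutral conditions that MOM ethers, lactone and aryl chloride tolerate.

Step 10
Reactants: 16 3-(bromomethyl)-5-chloro-6,8-bis(methoxymethoxy)isochromen-1-one
Product: 17 diethyl {[5-chloro-6,8-bis(methoxymethoxy)-1-oxoisochromen-3-yl]methyl}phosphonate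
Conditions: P(OEt)3, toluene, 110 °C
Reagents that add atoms: triethyl phosphite, CCOP(OCC)OCC
Why: The Michaelis–Arbuzov reaction of a reactive primary allylic-type bromide with triethyl phosphite needs only neutral heating, which none of the other groups should notice.

Step 11
Reactants: 18 2-deoxy-D-ribose
Product: 19 2-deoxy-D-ribono-1,4-lactone, (4S,5R)-4-hydroxy-5-(hydroxymethyl)oxolan-2-one
Conditions: Br2, H2O, rt; evaporation
Reagents that add atoms: none
Why: Bromine-water oxidation of an aldose oxidises only the anomeric carbon of the lactol and gives the stable 1,4-lactone, leaving the C3 and C4 stereocentres untouched.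

Step 12
Reactants: 19 2-deoxy-D-ribono-1,4-lactone
Product: 20 (4S,5R)-4-(tert-butyldimethylsilyloxy)-5-(tert-butyldimethylsilyloxymethyl)oxolan-2-one
Conditions: TBSCl, imidazole, DMF, rt
Reagents that add atoms: tert-butylchlorodimethylsilane, CC(C)(C)[Si](C)(C)Cl
Why: Imidazole-promoted silylation protects both hydroxyl groups in one operation and gives ethers that withstand organometallic addition and cold Lewis acid.

Step 13
Reactants: 20 (4S,5R)-4-(tert-butyldimethylsilyloxy)-5-(tert-butyldimethylsilyloxymethyl)oxolan-2-one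
Product: 21 (4S,5R)-4-(tert-butyldimethylsilyloxy)-5-(tert-butyldimethylsilyloxymethyl)-2-methyloxolan-2-ol (mixture at C2)
Conditions: CeCl3, MeLi, THF, −78 °C; then 20, −78 °C; H2O
Reagents that add atoms: methyllithium, [Li]C
Why: 1,2-Addition of an organocerium reagent to a lactone stops at the hemiketal because the tetrahedral alkoxide persists at −78 °C, the low basicity of MeCeCl2 should suppress enolisation and β-elimination of the C3 silyloxy group, and the new anomeric centre needs no control because step 14 erases it.

Step 14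
Reactants: 21 (4S,5R)-4-(tert-butyldimethylsilyloxy)-5-(tert-butyldimethylsilyloxymethyl)-2-methyloxolan-2-ol
Product: 23 (2R,3S,5S)-3-(tert-butyldimethylsilyloxy)-2-(tert-butyldimethylsilyloxymethyl)-5-methyloxolane, via oxocarbenium ion 22 (not isolated)
Conditions: Et3SiH, BF3·OEt2, CH2Cl2, −78 → −40 °C
Reagents that add atoms: none
Why: Lewis-acid ionisation followed by silane reduction (reductive deoxygenation of a hemiketal, as in C-glycoside synthesis) passes through oxocarbenium ion 22, whose favoured envelope holds the C3 silyloxy group pseudoaxial, so that inside attack delivers hydride cis to that oxygen and trans to the C2 side chain and thereby sets C5 as S with methyl cis to the side chain.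

Step 15
Reactants: 23 (2R,3S,5S)-3-(tert-butyldimethylsilyloxy)-2-(tert-butyldimethylsilyloxymethyl)-5-methyloxolane
Product: 24 [(2R,3S,5S)-3-(tert-butyldimethylsilyloxy)-5-methyloxolan-2-yl]methanol
Conditions: TFA, H2O, THF, 0 °C
Reagents that add atoms: none
Why: Acid-catalysed hydrolysis distinguishes the unhindered primary TBS ether from the secondary one on steric grounds, a selective desilylation that is routine for 3',5'-bis-O-TBS deoxynucleosides of the same ring pattern.

Step 16
Reactants: 24 [(2R,3S,5S)-3-(tert-butyldimethylsilyloxy)-5-methyloxolan-2-yl]methanol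
Product: 25 (2S,3S,5S)-3-(tert-butyldimethylsilyloxy)-5-methyloxolane-2-carbaldehyde (same spatial arrangement; the C2 descriptor changes with CIP priority)
Conditions: Dess–Martin periodinane, CH2Cl2, 0 °C → rt
Reagents that add atoms: none
Why: Dess–Martin oxidation stops at the aldehyde and is free of base, so epimerisation at C2 and β-elimination of the C3 silyloxy group should be avoided, and the crude aldehyde is used at once.

Step 17
Reactants: 25 (2S,3S,5S)-3-(tert-butyldimethylsilyloxy)-5-methyloxolane-2-carbaldehyde
Product: 26 (E)-3-[(2R,3S,5S)-3-(tert-butyldimethylsilyloxy)-5-methyloxolan-2-yl]prop-2-enal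
Conditions: Ph3P=CHCHO, toluene, 60 °C
Reagents that add atoms: (triphenylphosphoranylidene)acetaldehyde, O=CC=P(c1ccccc1)(c1ccccc1)c1ccccc1
Why: The Wittig reaction of the stabilised formyl ylide gives the E-enal, the α-alkoxy aldehyde is more electrophilic than the enal formed so that a second homologation should stay minor, and the weakly basic ylide leaves C2 intact.

Step 18
Reactants: 17 diethyl {[5-chloro-6,8-bis(methoxymethoxy)-1-oxoisochromen-3-yl]methyl}phosphonate; 26 (E)-3-[(2R,3S,5S)-3-(tert-butyldimethylsilyloxy)-5-methyloxolan-2-yl]prop-2-enal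
Product: 28 3-{(1E,3E)-4-[(2R,3S,5S)-3-(tert-butyldimethylsilyloxy)-5-methyloxolan-2-yl]buta-1,3-dienyl}-5-chloro-6,8-bis(methoxymethoxy)isochromen-1-one, via lithiated phosphonate 27 (not isolated)
Conditions: LiHMDS, THF, −78 °C; then 26, −78 → 0 °C
Reagents that add atoms: none
Why: In this Horner–Wadsworth–Emmons olefination the carbanion 27 is stabilised by the phosphoryl group and by conjugation through C3=C4 and ring A to the lactone carbonyl, as in the well-used (2-pyranon-6-yl)methylphosphonates, so reversible addition should lead to the E-alkene, and preforming the anion leaves no free base to attack the γ-hydrogen of the enal.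

Step 19
Reactants: 28 3-{(1E,3E)-4-[(2R,3S,5S)-3-(tert-butyldimethylsilyloxy)-5-methyloxolan-2-yl]buta-1,3-dienyl}-5-chloro-6,8-bis(methoxymethoxy)isochromen-1-one
Product: 29 5-chloro-6,8-dihydroxy-3-{(1E,3E)-4-[(2R,3S,5S)-3-hydroxy-5-methyloxolan-2-yl]buta-1,3-dienyl}isochromen-1-one (target)
Conditions: 3 M aq. HCl, THF, 40 °C
Reagents that add atoms: none
Why: Acid hydrolysis cleaves the two aryl MOM acetals and the secondary TBS ether in one operation, whereas lactone, aryl chloride and diene are inert to dilute acid and ionisation of the allylic C2–O bond is disfavoured by the neighbouring C3 oxygen and the electron-poor isocoumarin end of the diene.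

Compound list
1 | phloroglucinol | Oc1cc(O)cc(O)c1 | starting material
2 | 3,5-bis(methoxymethoxy)phenol | COCOc1cc(O)cc(OCOC)c1 | intermediate
3 | 2-bromo-3,5-bis(methoxymethoxy)phenol | COCOc1cc(O)c(Br)c(OCOC)c1 | intermediate
4 | [2-bromo-3,5-bis(methoxymethoxy)phenoxy]trimethylsilane | COCOc1cc(O[Si](C)(C)C)c(Br)c(OCOC)c1 | intermediate
5 | [2,4-bis(methoxymethoxy)-6-(trimethylsilyloxy)phenyl]lithium | COCOc1cc(O[Si](C)(C)C)c([Li])c(OCOC)c1 | intermediate
6 | lithium 3,5-bis(methoxymethoxy)-2-(trimethylsilyl)phenoxide | COCOc1cc([O-])c([Si](C)(C)C)c(OCOC)c1.[Li+] | intermediate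
7 | 3,5-bis(methoxymethoxy)-2-(trimethylsilyl)phenyl trifluoromethanesulfonate | COCOc1cc(OCOC)c([Si](C)(C)C)c(OS(=O)(=O)C(F)(F)F)c1 | intermediate
8 | propargyl alcohol | C#CCO | starting material
9 | triisopropyl(prop-2-ynyloxy)silane | C#CCO[Si](C(C)C)(C(C)C)C(C)C | intermediate
10 | carbon dioxide | O=C=O | starting material
11 | 3,5-bis(methoxymethoxy)benzyne | COCOC1=CC(OCOC)=CC#C1 | intermediate
12 | caesium 2,4-bis(methoxymethoxy)-6-[3-(triisopropylsilyloxy)prop-1-ynyl]benzoate | COCOc1cc(OCOC)c(C(=O)[O-])c(C#CCO[Si](C(C)C)(C(C)C)C(C)C)c1.[Cs+] | intermediate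
13 | 6,8-bis(methoxymethoxy)-3-(triisopropylsilyloxymethyl)isochromen-1-one | CC(C)[Si](C(C)C)(C(C)C)OCc1cc2cc(OCOC)cc(OCOC)c2c(=O)o1 | intermediate
14 | 5-chloro-6,8-bis(methoxymethoxy)-3-(triisopropylsilyloxymethyl)isochromen-1-one | CC(C)[Si](C(C)C)(C(C)C)OCc1cc2c(Cl)c(OCOC)cc(OCOC)c2c(=O)o1 | intermediate
15 | 5-chloro-3-(hydroxymethyl)-6,8-bis(methoxymethoxy)isochromen-1-one | OCc1cc2c(Cl)c(OCOC)cc(OCOC)c2c(=O)o1 | intermediate
16 | 3-(bromomethyl)-5-chloro-6,8-bis(methoxymethoxy)isochromen-1-one | BrCc1cc2c(Cl)c(OCOC)cc(OCOC)c2c(=O)o1 | intermediate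
17 | diethyl {[5-chloro-6,8-bis(methoxymethoxy)-1-oxoisochromen-3-yl]methyl}phosphonate | CCOP(=O)(OCC)Cc1cc2c(Cl)c(OCOC)cc(OCOC)c2c(=O)o1 | intermediate
18 | 2-deoxy-D-ribose | O=CC[C@H](O)[C@H](O)CO | starting material
19 | 2-deoxy-D-ribono-1,4-lactone | O=C1C[C@H](O)[C@@H](CO)O1 | intermediate
20 | (4S,5R)-4-(tert-butyldimethylsilyloxy)-5-(tert-butyldimethylsilyloxymethyl)oxolan-2-one | O=C1C[C@H](O[Si](C)(C)C(C)(C)C)[C@@H](CO[Si](C)(C)C(C)(C)C)O1 | intermediate
21 | (4S,5R)-4-(tert-butyldimethylsilyloxy)-5-(tert-butyldimethylsilyloxymethyl)-2-methyloxolan-2-ol | CC1(O)C[C@H](O[Si](C)(C)C(C)(C)C)[C@@H](CO[Si](C)(C)C(C)(C)C)O1 | intermediate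
22 | (2R,3S)-3-(tert-butyldimethylsilyloxy)-2-(tert-butyldimethylsilyloxymethyl)-5-methyl-3,4-dihydro-2H-furan-1-ium | CC1=[O+][C@H](CO[Si](C)(C)C(C)(C)C)[C@@H](O[Si](C)(C)C(C)(C)C)C1 | intermediate
23 | (2R,3S,5S)-3-(tert-butyldimethylsilyloxy)-2-(tert-butyldimethylsilyloxymethyl)-5-methyloxolane | C[C@H]1C[C@H](O[Si](C)(C)C(C)(C)C)[C@@H](CO[Si](C)(C)C(C)(C)C)O1 | intermediate
24 | [(2R,3S,5S)-3-(tert-butyldimethylsilyloxy)-5-methyloxolan-2-yl]methanol | C[C@H]1C[C@H](O[Si](C)(C)C(C)(C)C)[C@@H](CO)O1 | intermediate
25 | (2S,3S,5S)-3-(tert-butyldimethylsilyloxy)-5-methyloxolane-2-carbaldehyde | C[C@H]1C[C@H](O[Si](C)(C)C(C)(C)C)[C@@H](C=O)O1 | intermediate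
26 | (E)-3-[(2R,3S,5S)-3-(tert-butyldimethylsilyloxy)-5-methyloxolan-2-yl]prop-2-enal | C[C@H]1C[C@H](O[Si](C)(C)C(C)(C)C)[C@@H](/C=C/C=O)O1 | intermediate
27 | lithium salt of the α-carbanion of phosphonate 17 | CCOP(=O)(OCC)[CH-]c1cc2c(Cl)c(OCOC)cc(OCOC)c2c(=O)o1.[Li+] | intermediate
28 | 3-{(1E,3E)-4-[(2R,3S,5S)-3-(tert-butyldimethylsilyloxy)-5-methyloxolan-2-yl]buta-1,3-dienyl}-5-chloro-6,8-bis(methoxymethoxy)isochromen-1-one | C[C@H]1C[C@H](O[Si](C)(C)C(C)(C)C)[C@@H](/C=C/C=C/c2cc3c(Cl)c(OCOC)cc(OCOC)c3c(=O)o2)O1 | intermediate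
29 | 5-chloro-6,8-dihydroxy-3-{(1E,3E)-4-[(2R,3S,5S)-3-hydroxy-5-methyloxolan-2-yl]buta-1,3-dienyl}isochromen-1-one | C[C@H]1C[C@H](O)[C@@H](/C=C/C=C/c2cc3c(Cl)c(O)cc(O)c3c(=O)o2)O1 | target

Total step count: 19.
Longest linear sequence: 11 steps from phloroglucinol (steps 1, 2, 3, 4, 6, 7, 8, 9, 10, 18, 19). The oxolane branch needs 9 steps (11–19).

Steps most likely to fail

Step 6. Several processes could erode the coupling:
- unselective addition of the acetylide across the aryne
- protonation of the crowded arylcopper before it takes up CO2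
- 5-exo closure of the carboxylate
- fluoride attack on the TIPS ether

The fallback fixes the substitution pattern by cross-coupling instead of aryne polarisation. It sets out from phenol 2 (with alkyne 9 as partner) and rejoins the route at 13. Magnesium-mediated ortho-formylation (MgCl2, Et3N, paraformaldehyde; Casnati–Skattebøl reaction) should give 2-hydroxy-4,6-bis(methoxymethoxy)benzaldehyde F1 as the only isomer, because both ortho positions are equivalent. Tf2O and pyridine convert it into 2-formyl-3,5-bis(methoxymethoxy)phenyl trifluoromethanesulfonate F2. Sonogashira coupling with 9 (Pd(PPh3)2Cl2, CuI, Et3N) gives 2,4-bis(methoxymethoxy)-6-[3-(triisopropylsilyloxy)prop-1-ynyl]benzaldehyde F3. Pinnick oxidation (NaClO2, NaH2PO4, 2-methylbut-2-ene) gives 2,4-bis(methoxymethoxy)-6-[3-(triisopropylsilyloxy)prop-1-ynyl]benzoic acid F4. AgOTf-catalysed 6-endo-dig cycloisomerisation of the acid then closes ring B to 13.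

Step 7. Chlorine may enter at C7 or at C4 of the enol ester, or a second chlorination may follow the first. The fallback replaces steric control by the directing power of a free phenol. It sets out from 13 and rejoins at 14. Chelation-assisted cleavage of the MOM ether peri to the lactone carbonyl (MgBr2·OEt2, CH2Cl2) should give 8-hydroxy-6-(methoxymethoxy)-3-(triisopropylsilyloxymethyl)isochromen-1-one F5. The carbonyl-chelated phenol then directs SO2Cl2 (Et2O–CH2Cl2, 0 °C) to its para position, as in the chlorination of chelated resorcylates. This gives 5-chloro-8-hydroxy-6-(methoxymethoxy)-3-(triisopropylsilyloxymethyl)isochromen-1-one F6. MOMCl with i-Pr2NEt restores the C8 ether and delivers 14.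

Step 19. The acid needed for the less labile C6 MOM ether may ionise the dienylic C2–O bond of the oxolane, which would bring epimerisation, ring opening or isomerisation of the diene. The fallback exchanges the phenol protection for fluoride-labile groups once the fluoride-dependent aryne step is past. It sets out from 17 (with enal 26 as partner) and rejoins at 29. HCl in MeOH removes both MOM groups at the robust phosphonate stage and gives diethyl [(5-chloro-6,8-dihydroxy-1-oxoisochromen-3-yl)methyl]phosphonate F7. TBSCl and imidazole give diethyl {[6,8-bis(tert-butyldimethylsilyloxy)-5-chloro-1-oxoisochromen-3-yl]methyl}phosphonate F8. Deprotonation with LiHMDS and HWE olefination with 26 give 6,8-bis(tert-butyldimethylsilyloxy)-3-{(1E,3E)-4-[(2R,3S,5S)-3-(tert-butyldimethylsilyloxy)-5-methyloxolan-2-yl]buta-1,3-dienyl}-5-chloroisochromen-1-one F9. Pyridine-buffered HF·pyridine in THF then removes all three silyl groups without strong acid and gives 29.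

Further compounds
F1 | step 6 | 2-hydroxy-4,6-bis(methoxymethoxy)benzaldehyde | COCOc1cc(O)c(C=O)c(OCOC)c1
F2 | step 6 | 2-formyl-3,5-bis(methoxymethoxy)phenyl trifluoromethanesulfonate | COCOc1cc(OCOC)c(C=O)c(OS(=O)(=O)C(F)(F)F)c1
F3 | step 6 | 2,4-bis(methoxymethoxy)-6-[3-(triisopropylsilyloxy)prop-1-ynyl]benzaldehyde | COCOc1cc(OCOC)c(C=O)c(C#CCO[Si](C(C)C)(C(C)C)C(C)C)c1
F4 | step 6 | 2,4-bis(methoxymethoxy)-6-[3-(triisopropylsilyloxy)prop-1-ynyl]benzoic acid | COCOc1cc(OCOC)c(C(=O)O)c(C#CCO[Si](C(C)C)(C(C)C)C(C)C)c1
F5 | step 7 | 8-hydroxy-6-(methoxymethoxy)-3-(triisopropylsilyloxymethyl)isochromen-1-one | CC(C)[Si](C(C)C)(C(C)C)OCc1cc2cc(OCOC)cc(O)c2c(=O)o1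
F6 | step 7 | 5-chloro-8-hydroxy-6-(methoxymethoxy)-3-(triisopropylsilyloxymethyl)isochromen-1-one | CC(C)[Si](C(C)C)(C(C)C)OCc1cc2c(Cl)c(OCOC)cc(O)c2c(=O)o1
F7 | step 19 | diethyl [(5-chloro-6,8-dihydroxy-1-oxoisochromen-3-yl)methyl]phosphonate | CCOP(=O)(OCC)Cc1cc2c(Cl)c(O)cc(O)c2c(=O)o1
F8 | step 19 | diethyl {[6,8-bis(tert-butyldimethylsilyloxy)-5-chloro-1-oxoisochromen-3-yl]methyl}phosphonate | CCOP(=O)(OCC)Cc1cc2c(Cl)c(O[Si](C)(C)C(C)(C)C)cc(O[Si](C)(C)C(C)(C)C)c2c(=O)o1
F9 | step 19 | 6,8-bis(tert-butyldimethylsilyloxy)-3-{(1E,3E)-4-[(2R,3S,5S)-3-(tert-butyldimethylsilyloxy)-5-methyloxolan-2-yl]buta-1,3-dienyl}-5-chloroisochromen-1-one | C[C@H]1C[C@H](O[Si](C)(C)C(C)(C)C)[C@@H](/C=C/C=C/c2cc3c(Cl)c(O[Si](C)(C)C(C)(C)C)cc(O[Si](C)(C)C(C)(C)C)c3c(=O)o2)O1
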